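**Retrosynthetic overview**
1. The target reads as a tetramer, units 1 to 4 (the 2-aryl group of a 2R unit is α). All rings and all C2/C3 centres come with (−)- and (+)-epicatechin, so no ring is formed. Only three C4–aryl bonds and their C4 centres must be made.
2. Last cut: C4 (ring C, unit 1)–C6 (ring A, unit 2). It is made as a one-pot union of two electrophilic carbons. The C6–I of an iodo trimer is reversed to C6–Mg and then C6–Zn, and this captures the C4 cation of an uncapped perbenzyl epicatechin C4 ether.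
3. Enabling feature: C4 of unit 1 is benzylic to a ring A whose O1, O5 and O7 stand ortho/para to C4a, which makes the cation easy to form. The axial 3α-oxygen next to C4 directs attack to the β face. C6 of unit 2 lies between O5 and O7, which hold a metal there, and it carries the only iodine beside the bromine caps on C8.
4. Before that: C4 (unit 2)–C8 (unit 3) by Friedel–Crafts alkylation of the unit 3–4 dimer with a 6-iodo-8-bromo unit 2 ether, where iodine serves first as a cap and later as the address. C4 (unit 3)–C6 (unit 4) is made by the same iodide-to-zinc union on monomers.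
5. Order of unions: 3–4, then 2–3, then 1–2. One hydrogenolysis then removes twenty benzyl groups and two bromines.

Key step: step 12

Assumption: (+)-epicatechin (ent-epicatechin, 2S,3S) is taken as a purchasable compound; it is also the C2 epimer that (+)-catechin gives in hot aqueous base.

Step 1
Reactants: 1 (−)-epicatechin
Product: 2 5,7,3',4'-tetra-O-benzyl-(−)-epicatechin
Conditions: BnBr, K2CO3, DMF, 0 °C to rt
Reagents that add atoms: benzyl bromide BrCc1ccccc1
Why: Williamson ether synthesis in which K2CO3 deprotonates only the four phenols, so the 3-OH stays free and C2 and C3 are not touched.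

Step 2
Reactants: 2 5,7,3',4'-tetra-O-benzyl-(−)-epicatechin
Product: 3 3,5,7,3',4'-penta-O-benzyl-(−)-epicatechin
Conditions: NaH, BnBr, DMF, 0 °C to rt
Reagents that add atoms: benzyl bromide BrCc1ccccc1
Why: Williamson ether synthesis on the 3-alkoxide removes the last acidic proton, which the organometallic steps could not tolerate, without touching a stereocentre.

Step 3
Reactants: 3 3,5,7,3',4'-penta-O-benzyl-(−)-epicatechin
Product: 4 4β-(2-ethoxyethoxy)-3,5,7,3',4'-penta-O-benzyl-(−)-epicatechin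
Conditions: DDQ, EtOCH2CH2OH, CH2Cl2, rt
Reagents that add atoms: 2-ethoxyethanol CCOCCO
Why: Benzylic oxidation by hydride abstraction with DDQ (known C4 oxygenation of benzylated flavan-3-ols) gives the C4 cation stabilised by O1, O5 and O7, which the alcohol traps from the β face anti to the axial 3α-benzyloxy group.

Step 4
Reactants: 5 (+)-epicatechin
Product: 6 5,7,3',4'-tetra-O-benzyl-(+)-epicatechin
Conditions: BnBr, K2CO3, DMF, 0 °C to rt
Reagents that add atoms: benzyl bromide BrCc1ccccc1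
Why: Williamson ether synthesis on the four phenols only, as in step 1, with C2 and C3 untouched.

Step 5
Reactants: 6 5,7,3',4'-tetra-O-benzyl-(+)-epicatechin
Product: 7 3,5,7,3',4'-penta-O-benzyl-(+)-epicatechin
Conditions: NaH, BnBr, DMF, 0 °C to rt
Reagents that add atoms: benzyl bromide BrCc1ccccc1
Why: Williamson ether synthesis on the 3-alkoxide, as in step 2.

Step 6
Reactants: 7 3,5,7,3',4'-penta-O-benzyl-(+)-epicatechin
Product: 8 8-bromo-3,5,7,3',4'-penta-O-benzyl-(+)-epicatechin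
Conditions: NBS, CH2Cl2, −78 to 0 °C
Reagents that add atoms: N-bromosuccinimide O=C1CCC(=O)N1Br
Why: Electrophilic aromatic bromination goes to C8, the most nucleophilic and least crowded position of ring A, as is known for benzylated flavan-3-ols.

Step 7
Reactants: 8 8-bromo-3,5,7,3',4'-penta-O-benzyl-(+)-epicatechin
Product: 9 8-bromo-6-iodo-3,5,7,3',4'-penta-O-benzyl-(+)-epicatechin
Conditions: NIS, CF3CO2H (cat.), MeCN–CH2Cl2, 0 °C to rt, dark
Reagents that add atoms: N-iodosuccinimide O=C1CCC(=O)N1I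
Why: Electrophilic aromatic iodination can only reach C6, the last free position of the trioxygenated ring A, in line with the known 6,8-dihalogenation of these ethers.

Step 8
Reactants: 9 8-bromo-6-iodo-3,5,7,3',4'-penta-O-benzyl-(+)-epicatechin; 4 4β-(2-ethoxyethoxy)-3,5,7,3',4'-penta-O-benzyl-(−)-epicatechin
Product: 12 deca-O-benzyl epicatechin-(4β→6)-(8-bromo-ent-epicatechin), via arylmagnesium chloride 10 (not isolated), via arylzinc chloride 11 (not isolated)
Conditions: iPrMgCl·LiCl, THF, −20 °C; ZnCl2, −20 °C; Me3SiOTf, CH2Cl2, −78 °C, then 4 added slowly, −78 to −40 °C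
Reagents that add atoms: none
Why: Proposed new method: this rehearses the sequence of step 12 on monomers, namely selective iodine–magnesium exchange at C6 (C8–Br untouched), transmetalation to zinc, and ipso attack of the Me3SiOTf-generated C4 cation of 4 on the zinc-bearing carbon from the β face anti to the axial 3α-benzyloxy group, which sets the 4β (3,4-trans) centre; the closest known types are the Lewis-acid-promoted arylation of oxocarbenium ions by arylzinc halides and the coupling of flavan-8-ylboronic acids with flavan C4 ethers.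

Step 9
Reactants: 8 8-bromo-3,5,7,3',4'-penta-O-benzyl-(+)-epicatechin
Product: 13 8-bromo-4α-(2-ethoxyethoxy)-3,5,7,3',4'-penta-O-benzyl-(+)-epicatechin
Conditions: DDQ, EtOCH2CH2OH, CH2Cl2, rt
Reagents that add atoms: 2-ethoxyethanol CCOCCO
Why: Benzylic oxidation with DDQ, known also for 8-bromo flavan-3-ol ethers, gives the C4 cation, which the alcohol traps from the α face anti to the axial 3β-benzyloxy group of the ent series.

Step 10
Reactants: 13 8-bromo-4α-(2-ethoxyethoxy)-3,5,7,3',4'-penta-O-benzyl-(+)-epicatechin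
Product: 14 8-bromo-6-iodo-4α-(2-ethoxyethoxy)-3,5,7,3',4'-penta-O-benzyl-(+)-epicatechin
Conditions: NIS, NaHCO3 (solid buffer), MeCN–CH2Cl2, rt, dark
Reagents that add atoms: N-iodosuccinimide O=C1CCC(=O)N1I
Why: Electrophilic aromatic iodination at C6, the only free carbon of ring A, is run acid-free so that the acid-labile C4 ether survives.

Step 11
Reactants: 14 8-bromo-6-iodo-4α-(2-ethoxyethoxy)-3,5,7,3',4'-penta-O-benzyl-(+)-epicatechin; 12 deca-O-benzyl epicatechin-(4β→6)-(8-bromo-ent-epicatechin)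
Product: 15 pentadeca-O-benzyl (8-bromo-6-iodo-ent-epicatechin)-(4α→8)-epicatechin-(4β→6)-(8-bromo-ent-epicatechin)
Conditions: Me3SiOTf (cat.), 4 Å molecular sieves, CH2Cl2, −78 to −30 °C
Reagents that add atoms: none
Why: Friedel–Crafts alkylation in which Me3SiOTf ionises the C4 ether of 14, whose ring A is silenced by iodine on C6 and bromine on C8 and so cannot attack itself, and the cation is taken by C8 of unit 3, the most nucleophilic free carbon of 12, from the α face anti to the axial 3β-benzyloxy group, which sets the 4α (3,4-trans) centre.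

Step 12
Reactants: 15 pentadeca-O-benzyl (8-bromo-6-iodo-ent-epicatechin)-(4α→8)-epicatechin-(4β→6)-(8-bromo-ent-epicatechin); 4 4β-(2-ethoxyethoxy)-3,5,7,3',4'-penta-O-benzyl-(−)-epicatechin
Product: 18 icosa-O-benzyl derivative of the target with bromine on C8 of both ent-epicatechin units, via trimer arylmagnesium chloride 16 (not isolated), via trimer arylzinc chloride 17 (not isolated)
Conditions: iPrMgCl·LiCl (1.1 equiv), THF, −20 °C; ZnCl2 (1.2 equiv), −20 °C; Me3SiOTf (1.2 equiv), CH2Cl2, −78 °C, then 4 (0.95 equiv) added slowly, −78 to −40 °C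
Reagents that add atoms: none
Why: Proposed new method: iPrMgCl·LiCl exchanges only the C6–I bond of unit 2 (a C–I bond exchanges far faster than the two C8–Br bonds, and the benzyloxy groups on C5 and C7 chelate and inductively stabilise the new C6–metal bond), ZnCl2 turns the aryl Grignard 16 into the Lewis-acid-tolerant arylzinc 17, Me3SiOTf ionises the C4–O bond of 4 to the benzylic cation that O1, O5 and O7 of its ring A stabilise, and this cation attacks C6 ipso to zinc, after which loss of the zinc fragment restores ring A. Two carbons that are both electrophilic in 15 (C6–I) and 4 (C4–O) are thus joined by polarity reversal at C6; the closest known reaction types are the Lewis-acid-promoted arylation of oxocarbenium ions by arylzinc halides in C-aryl glycoside synthesis, the coupling of flavan-8-ylboronic acids with flavan C4 ethers, and the addition of 8-lithiated flavans to flavan-4-ones. No ring is closed. The one new stereocentre, C4 of unit 1, is set by the substrate: the axial 3α-benzyloxy group shields the α face of the half-chair cation, so the aryl group enters pseudoaxially from the β face (3,4-trans, 4β), as in the known substitutions at C4 of epicatechin ethers. The step needs site selectivity for C6 of unit 2 over C6–H of unit 3 and over C8–H and C6–H of ring A in 4 and in 18, and this is secured because only that carbon carries the electron-releasing C–Zn σ bond, while C8 of units 2 and 4 stays blocked by bromine. Slow addition of 4 as the limiting partner into 17 and Me3SiOTf keeps the cation dilute beside a large excess of the best nucleophile.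

Step 13
Reactants: 18 icosa-O-benzyl derivative of the target with bromine on C8 of both ent-epicatechin units
Product: 19 target
Conditions: H2 (1 atm), Pd(OH)2/C, Et3N, THF–MeOH–H2O, rt
Reagents that add atoms: none
Why: Catalytic hydrogenolysis cleaves the twenty benzyl ethers and reduces both aryl bromides in one operation (known joint removal of benzyl groups and bromine caps from flavan oligomers), Et3N binds the HBr that would otherwise cleave the acid-labile interflavan bonds, and no stereocentre is touched.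

**Compound list**
1 | (−)-epicatechin, (2R,3R) | Oc1cc(O)c2c(c1)O[C@H](c1ccc(O)c(O)c1)[C@H](O)C2 | starting material
2 | 5,7,3',4'-tetra-O-benzyl-(−)-epicatechin | O(Cc9ccccc9)c1cc(OCc9ccccc9)c2c(c1)O[C@H](c1ccc(OCc9ccccc9)c(OCc9ccccc9)c1)[C@H](O)C2 | intermediate
3 | 3,5,7,3',4'-penta-O-benzyl-(−)-epicatechin | O(Cc9ccccc9)c1cc(OCc9ccccc9)c2c(c1)O[C@H](c1ccc(OCc9ccccc9)c(OCc9ccccc9)c1)[C@H](OCc9ccccc9)C2 | intermediate
4 | 4β-(2-ethoxyethoxy)-3,5,7,3',4'-penta-O-benzyl-(−)-epicatechin (2,3-cis, 3,4-trans) | O(Cc9ccccc9)c1cc(OCc9ccccc9)c2c(c1)O[C@H](c1ccc(OCc9ccccc9)c(OCc9ccccc9)c1)[C@H](OCc9ccccc9)[C@H]2OCCOCC | intermediate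
5 | (+)-epicatechin (ent-epicatechin), (2S,3S) | c1c(O)cc2c(c1O)C[C@H](O)[C@H](c1ccc(O)c(O)c1)O2 | starting material
6 | 5,7,3',4'-tetra-O-benzyl-(+)-epicatechin | c1c(OCc9ccccc9)cc2c(c1OCc9ccccc9)C[C@H](O)[C@H](c1ccc(OCc9ccccc9)c(OCc9ccccc9)c1)O2 | intermediate
7 | 3,5,7,3',4'-penta-O-benzyl-(+)-epicatechin | c1c(OCc9ccccc9)cc2c(c1OCc9ccccc9)C[C@H](OCc9ccccc9)[C@H](c1ccc(OCc9ccccc9)c(OCc9ccccc9)c1)O2 | intermediate
8 | 8-bromo-3,5,7,3',4'-penta-O-benzyl-(+)-epicatechin | c1c(OCc9ccccc9)c(Br)c2c(c1OCc9ccccc9)C[C@H](OCc9ccccc9)[C@H](c1ccc(OCc9ccccc9)c(OCc9ccccc9)c1)O2 | intermediate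
9 | 8-bromo-6-iodo-3,5,7,3',4'-penta-O-benzyl-(+)-epicatechin | Ic1c(OCc9ccccc9)c(Br)c2c(c1OCc9ccccc9)C[C@H](OCc9ccccc9)[C@H](c1ccc(OCc9ccccc9)c(OCc9ccccc9)c1)O2 | intermediate
10 | 8-bromo-6-(chloromagnesio)-3,5,7,3',4'-penta-O-benzyl-(+)-epicatechin | Cl[Mg]c1c(OCc9ccccc9)c(Br)c2c(c1OCc9ccccc9)C[C@H](OCc9ccccc9)[C@H](c1ccc(OCc9ccccc9)c(OCc9ccccc9)c1)O2 | intermediate
11 | 8-bromo-6-(chlorozincio)-3,5,7,3',4'-penta-O-benzyl-(+)-epicatechin | Cl[Zn]c1c(OCc9ccccc9)c(Br)c2c(c1OCc9ccccc9)C[C@H](OCc9ccccc9)[C@H](c1ccc(OCc9ccccc9)c(OCc9ccccc9)c1)O2 | intermediate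
12 | deca-O-benzyl epicatechin-(4β→6)-(8-bromo-ent-epicatechin) | c1c(OCc9ccccc9)cc(OCc9ccccc9)c3c1O[C@H](c1ccc(OCc9ccccc9)c(OCc9ccccc9)c1)[C@H](OCc9ccccc9)[C@H]3c1c(OCc9ccccc9)c(Br)c3c(c1OCc9ccccc9)C[C@H](OCc9ccccc9)[C@H](c1ccc(OCc9ccccc9)c(OCc9ccccc9)c1)O3 | intermediate
13 | 8-bromo-4α-(2-ethoxyethoxy)-3,5,7,3',4'-penta-O-benzyl-(+)-epicatechin (2,3-cis, 3,4-trans) | c1c(OCc9ccccc9)c(Br)c2c(c1OCc9ccccc9)[C@@H](OCCOCC)[C@H](OCc9ccccc9)[C@H](c1ccc(OCc9ccccc9)c(OCc9ccccc9)c1)O2 | intermediate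
14 | 8-bromo-6-iodo-4α-(2-ethoxyethoxy)-3,5,7,3',4'-penta-O-benzyl-(+)-epicatechin | Ic1c(OCc9ccccc9)c(Br)c2c(c1OCc9ccccc9)[C@@H](OCCOCC)[C@H](OCc9ccccc9)[C@H](c1ccc(OCc9ccccc9)c(OCc9ccccc9)c1)O2 | intermediate
15 | pentadeca-O-benzyl (8-bromo-6-iodo-ent-epicatechin)-(4α→8)-epicatechin-(4β→6)-(8-bromo-ent-epicatechin) | Ic1c(OCc9ccccc9)c(Br)c2c(c1OCc9ccccc9)[C@@H](c1c(OCc9ccccc9)cc(OCc9ccccc9)c3c1O[C@H](c1ccc(OCc9ccccc9)c(OCc9ccccc9)c1)[C@H](OCc9ccccc9)[C@H]3c1c(OCc9ccccc9)c(Br)c3c(c1OCc9ccccc9)C[C@H](OCc9ccccc9)[C@H](c1ccc(OCc9ccccc9)c(OCc9ccccc9)c1)O3)[C@H](OCc9ccccc9)[C@H](c1ccc(OCc9ccccc9)c(OCc9ccccc9)c1)O2 | intermediate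
16 | trimer 15 with MgCl in place of iodine on C6 of unit 2 | Cl[Mg]c1c(OCc9ccccc9)c(Br)c2c(c1OCc9ccccc9)[C@@H](c1c(OCc9ccccc9)cc(OCc9ccccc9)c3c1O[C@H](c1ccc(OCc9ccccc9)c(OCc9ccccc9)c1)[C@H](OCc9ccccc9)[C@H]3c1c(OCc9ccccc9)c(Br)c3c(c1OCc9ccccc9)C[C@H](OCc9ccccc9)[C@H](c1ccc(OCc9ccccc9)c(OCc9ccccc9)c1)O3)[C@H](OCc9ccccc9)[C@H](c1ccc(OCc9ccccc9)c(OCc9ccccc9)c1)O2 | intermediate
17 | trimer 15 with ZnCl in place of iodine on C6 of unit 2 | Cl[Zn]c1c(OCc9ccccc9)c(Br)c2c(c1OCc9ccccc9)[C@@H](c1c(OCc9ccccc9)cc(OCc9ccccc9)c3c1O[C@H](c1ccc(OCc9ccccc9)c(OCc9ccccc9)c1)[C@H](OCc9ccccc9)[C@H]3c1c(OCc9ccccc9)c(Br)c3c(c1OCc9ccccc9)C[C@H](OCc9ccccc9)[C@H](c1ccc(OCc9ccccc9)c(OCc9ccccc9)c1)O3)[C@H](OCc9ccccc9)[C@H](c1ccc(OCc9ccccc9)c(OCc9ccccc9)c1)O2 | intermediate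
18 | icosa-O-benzyl derivative of the target with bromine on C8 of both ent-epicatechin units | O(Cc9ccccc9)c1cc(OCc9ccccc9)c2c(c1)O[C@H](c1ccc(OCc9ccccc9)c(OCc9ccccc9)c1)[C@H](OCc9ccccc9)[C@H]2c1c(OCc9ccccc9)c(Br)c2c(c1OCc9ccccc9)[C@@H](c1c(OCc9ccccc9)cc(OCc9ccccc9)c3c1O[C@H](c1ccc(OCc9ccccc9)c(OCc9ccccc9)c1)[C@H](OCc9ccccc9)[C@H]3c1c(OCc9ccccc9)c(Br)c3c(c1OCc9ccccc9)C[C@H](OCc9ccccc9)[C@H](c1ccc(OCc9ccccc9)c(OCc9ccccc9)c1)O3)[C@H](OCc9ccccc9)[C@H](c1ccc(OCc9ccccc9)c(OCc9ccccc9)c1)O2 | intermediate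
19 | target | Oc1cc(O)c2c(c1)O[C@H](c1ccc(O)c(O)c1)[C@H](O)[C@H]2c1c(O)cc2c(c1O)[C@@H](c1c(O)cc(O)c3c1O[C@H](c1ccc(O)c(O)c1)[C@H](O)[C@H]3c1c(O)cc3c(c1O)C[C@H](O)[C@H](c1ccc(O)c(O)c1)O3)[C@H](O)[C@H](c1ccc(O)c(O)c1)O2 | target

Total steps: 13. Longest linear sequence: 8 steps (5 → 6 → 7 → 8 → 9 → 12 → 15 → 18 → 19).

**Steps most likely to fail**

1. **Step 12.** Ipso attack at the doubly flanked, zinc-bearing C6 may be too slow. The cation could then be consumed in three other ways: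
   - attack on ring A of a second molecule of 4 or of the product (self-condensation, chain growth);
   - loss of H-3;
   - hydride transfer from isopropylzinc residues.

   The fallback is the known halogen-capped Friedel–Crafts 4→6 coupling. It blocks every competing nucleophilic carbon instead of activating one carbon. It sets out from 15 and 4 and comes back to the route at 19. The iodine of 15 is exchanged with iPrMgCl·LiCl and the aryl Grignard is quenched with MeOH, which should give the deiodinated trimer F1. One equivalent of NBS brominates C6 of unit 3, the only free carbon on the only halogen-free ring A, to give the tribromo trimer F2. In parallel, 4 is brominated at C6 and C8 with two equivalents of NBS to give the fully capped electrophile F3. F3 (in excess) and F2 with Me3SiOTf in CH2Cl2 can then meet only at C6 of unit 2 and should give the pentabromo tetramer F4. The conditions of step 13 take F4 to 19.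

2. **Step 8.** The same competition between ipso attack and self-condensation of 4 can occur on the monomers, and the exchange may be incomplete. The fallback sets out from 9 and comes back at 12. After iodine–magnesium exchange, 9 is trapped with B(OMe)3 and hydrolysed mildly to the isolated flavan-6-ylboronic acid F5. F5 is used in excess and coupled with 4 under Me3SiOTf. This is the known Lewis-acid-promoted coupling of flavanylboronic acids with C4 ethers, and it should give 12.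

3. **Step 13.** Twenty-two reductive events on one molecule may stall. Possible causes are catalyst poisoning by bromide, acid cleavage of interflavan bonds, and air oxidation of the free polyphenol during a long reaction. The fallback separates the two tasks. It sets out from 18 and comes back at 19. Bromine–lithium exchange (n-BuLi, THF, −78 °C) followed by MeOH should give the bromine-free icosa-O-benzyl tetramer F6. F6 is then debenzylated by halide-free and base-free hydrogenolysis over Pd(OH)2/C to 19.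

**Further compounds**
F1 | step 12 | pentadeca-O-benzyl (8-bromo-ent-epicatechin)-(4α→8)-epicatechin-(4β→6)-(8-bromo-ent-epicatechin) | c1c(OCc9ccccc9)c(Br)c2c(c1OCc9ccccc9)[C@@H](c1c(OCc9ccccc9)cc(OCc9ccccc9)c3c1O[C@H](c1ccc(OCc9ccccc9)c(OCc9ccccc9)c1)[C@H](OCc9ccccc9)[C@H]3c1c(OCc9ccccc9)c(Br)c3c(c1OCc9ccccc9)C[C@H](OCc9ccccc9)[C@H](c1ccc(OCc9ccccc9)c(OCc9ccccc9)c1)O3)[C@H](OCc9ccccc9)[C@H](c1ccc(OCc9ccccc9)c(OCc9ccccc9)c1)O2
F2 | step 12 | pentadeca-O-benzyl (8-bromo-ent-epicatechin)-(4α→8)-(6-bromoepicatechin)-(4β→6)-(8-bromo-ent-epicatechin) | c1c(OCc9ccccc9)c(Br)c2c(c1OCc9ccccc9)[C@@H](c1c(OCc9ccccc9)c(Br)c(OCc9ccccc9)c3c1O[C@H](c1ccc(OCc9ccccc9)c(OCc9ccccc9)c1)[C@H](OCc9ccccc9)[C@H]3c1c(OCc9ccccc9)c(Br)c3c(c1OCc9ccccc9)C[C@H](OCc9ccccc9)[C@H](c1ccc(OCc9ccccc9)c(OCc9ccccc9)c1)O3)[C@H](OCc9ccccc9)[C@H](c1ccc(OCc9ccccc9)c(OCc9ccccc9)c1)O2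
F3 | step 12 | 6,8-dibromo-4β-(2-ethoxyethoxy)-3,5,7,3',4'-penta-O-benzyl-(−)-epicatechin | O(Cc9ccccc9)c1c(Br)c(OCc9ccccc9)c2c(c1Br)O[C@H](c1ccc(OCc9ccccc9)c(OCc9ccccc9)c1)[C@H](OCc9ccccc9)[C@H]2OCCOCC
F4 | step 12 | icosa-O-benzyl derivative of the target with bromine on C6 of units 1 and 3 and on C8 of units 1, 2 and 4 | O(Cc9ccccc9)c1c(Br)c(OCc9ccccc9)c2c(c1Br)O[C@H](c1ccc(OCc9ccccc9)c(OCc9ccccc9)c1)[C@H](OCc9ccccc9)[C@H]2c1c(OCc9ccccc9)c(Br)c2c(c1OCc9ccccc9)[C@@H](c1c(OCc9ccccc9)c(Br)c(OCc9ccccc9)c3c1O[C@H](c1ccc(OCc9ccccc9)c(OCc9ccccc9)c1)[C@H](OCc9ccccc9)[C@H]3c1c(OCc9ccccc9)c(Br)c3c(c1OCc9ccccc9)C[C@H](OCc9ccccc9)[C@H](c1ccc(OCc9ccccc9)c(OCc9ccccc9)c1)O3)[C@H](OCc9ccccc9)[C@H](c1ccc(OCc9ccccc9)c(OCc9ccccc9)c1)O2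
F5 | step 8 | 8-bromo-3,5,7,3',4'-penta-O-benzyl-(+)-epicatechin-6-ylboronic acid | OB(O)c1c(OCc9ccccc9)c(Br)c2c(c1OCc9ccccc9)C[C@H](OCc9ccccc9)[C@H](c1ccc(OCc9ccccc9)c(OCc9ccccc9)c1)O2
F6 | step 13 | icosa-O-benzyl derivative of the target | O(Cc9ccccc9)c1cc(OCc9ccccc9)c2c(c1)O[C@H](c1ccc(OCc9ccccc9)c(OCc9ccccc9)c1)[C@H](OCc9ccccc9)[C@H]2c1c(OCc9ccccc9)cc2c(c1OCc9ccccc9)[C@@H](c1c(OCc9ccccc9)cc(OCc9ccccc9)c3c1O[C@H](c1ccc(OCc9ccccc9)c(OCc9ccccc9)c1)[C@H](OCc9ccccc9)[C@H]3c1c(OCc9ccccc9)cc3c(c1OCc9ccccc9)C[C@H](OCc9ccccc9)[C@H](c1ccc(OCc9ccccc9)c(OCc9ccccc9)c1)O3)[C@H](OCc9ccccc9)[C@H](c1ccc(OCc9ccccc9)c(OCc9ccccc9)c1)O2
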